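## The problem

Magnone B, compound 15, is a monocyclic lignan: a tetrahydrofuran (O1, C2, C3, C4, C5) with a 3,4,5-trimethoxyphenyl group on C2, a hydroxymethyl group (C6) on C3 and a 3,4-dimethoxybenzoyl group (carbonyl carbon C7) on C4. Its backbone is the four-carbon chain C2–C3–C4–C7 with an aryl ring at each end and the one-carbon arms C6 and C5 on the inner carbons, so a synthesis has to build this chain with the two different aryl groups at the correct ends and decide which arm closes onto which benzylic carbon. Three contiguous stereocentres (2S,3R,4R) are required, 2,3-trans and 3,4-cis; C3 and C4 are best set together on a cyclic template, after which the C3 substituent can direct C2, whereas C2 is a poor handle for the other two. C4 is α to the aryl ketone and cis to its C3 neighbour, so it will epimerise if the free ketone meets base or hot acid. The same ketone has the ring oxygen in the β position (risk of E1cB ring opening) and the C6 hydroxyl in the γ position (risk of hemiketal formation). The C2–O1 bond is a benzylic ether of an electron-rich arene and will not survive strong acid, hydrogenolysis or excess oxidant. The enabling feature is this same O1–C2 bond: in the ring-opened 1,4-diol, C2 is the only benzylic CH2, it sits on the oxidisable trimethoxyphenyl ring, and the C5 hydroxyl captures a C2 cation in a five-membered closure, whereas the C6 hydroxyl could only form an oxetane.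

## Retrosynthesis

**15 ⇒ 14.** No skeletal bond is cut; the C7 ketone is masked as the ethylene ketal 14. With C7 as a ketal, C4 cannot enolise, the β-alkoxy and γ-hydroxy ketone motifs do not exist, and the dimethoxyphenyl ring has no benzylic hydrogen. The forward reaction is a plain, mild hydrolysis as the last step.

**14 ⇒ 13.** The O1–C2 bond is cut, opening the ring to the diol 13, in which C2 is an unfunctionalised benzylic CH2. Cutting O1–C5 instead would need a C2 carbinol of defined configuration, set by a reagent, and cutting a ring C–C bond would discard the lignan chain logic. The O1–C2 cut removes the ring and one stereocentre together and leaves a two-stereocentre acyclic diol. The forward reaction must oxidise C2–H and nothing else, close the five-membered ether through the C5 hydroxyl, and place the aryl group trans to the C3 substituent.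

**13 ⇒ 12.** The two CH2OH groups are traced back to one lactone: C6 to the carbonyl and C5 to the acetal carbon of the γ-menthyloxy butyrolactone 12. At C3 the ring bond and the exocyclic bond exchange roles between lactone and tetrahydrofuran, so the trans lactone is the precursor of the 3,4-cis ether. The forward reaction is exhaustive hydride reduction with loss of the auxiliary alcohol 4; the dioxolane is inert to it.

**12 ⇒ 11.** The C7 dioxolane is exchanged for the dithiane of 11. The exchange is placed at the lactone stage because 11 has no free hydroxyl; in the diol, the C6 hydroxyl would intercept the C7 thionium ion as a five-membered mixed ketal. The forward reaction must replace sulfur by oxygen without passing through the free ketone.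

**11 ⇒ 5 + 7 + 8.** The bonds C4–C7 and C2–C3 are cut, giving three simple pieces. C7 is an acyl anion (lithiated dithiane 9 from dithiane 7), C4 the β-carbon of butenolide 5, C3 the α-carbon of the derived enolate 10 and C2 the benzylic electrophile 8. A C3–C4 cut (coupling of two different C6C3 units) would offer no comparable stereocontrol. The forward reaction is a one-pot conjugate addition and enolate alkylation; the C5 acetal controls C4 and C4 controls C3.

**5 ⇒ 3 + 4; 3 ⇒ 1; 7 ⇒ 6.** Butenolide 5 is the menthyl acetal of hydroxybutenolide 3, the photooxygenation product of furfural 1, with (−)-menthol 4 as the only source of chirality. Dithiane 7 comes from 3,4-dimethoxybenzaldehyde 6.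

## Roads not taken

Alternative 1: The C4–C7 cut is kept, but C2–C3 is made by an aldol reaction. The aldol adduct A1 (carbinol epimers) would arise in one pot when enolate 10 is trapped with 3,4,5-trimethoxybenzaldehyde A2 in place of the benzyl bromide.
- Merit: the C2 oxygen arrives with the carbon, so ring closure needs only ionisation of a benzylic alcohol. This is a more dependable route to the C2 cation than C–H abstraction, and in this respect this road is the better one. The step count is about the same.
- Weak points: the cyclodehydration needs acid, which a C7 ketal would not survive, so the dithiane must be carried to the end and removed from a molecule with a benzylic ether and a free γ-hydroxyl. The aldol adds a stereocentre of no value, and the aldolate can revert.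
- What the chosen plan sets against it: single-diastereomer intermediates from a clean benzylation, ring closure under buffered non-acidic conditions, and a final step that is a simple ketal hydrolysis. This road is kept as the fallback for the key step.

Alternative 2: C3–C6 and C4–C7 are cut together. The cis-fused cyclobutene A5 would come from a gold-catalysed [2+2] cycloaddition between the dihydrofuran A3, (S)-2-(3,4,5-trimethoxyphenyl)-2,5-dihydrofuran, and the alkyne A4, 4-ethynyl-1,2-dimethoxybenzene. A catalyst such as [(t-Bu)2(2-biphenylyl)PAu(NCMe)]SbF6 (monovalent gold) would be used. Ozonolysis of A5 would then give the C7 ketone and a C6 aldehyde, the latter to be reduced selectively.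
- Merit: on paper it is the shortest and most convergent road, and the 3,4-cis relationship follows from the ring fusion.
- Weak points:
  - Such cycloadditions are established for electron-rich, more substituted alkenes, not for a 1,2-disubstituted allylic ether alkene.
  - Nothing in A3 distinguishes C3 from C4 well enough to fix the regiochemistry.
  - Ozone also attacks trimethoxyphenyl rings.
  - The ozonolysis of A5 leaves a 1,4-dicarbonyl array with both α-centres epimerisable.
  - A3 itself needs an asymmetric arylation.
- Comparison: it is better in step count; the chosen plan has built-in regiochemistry and close precedent for every step.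

Alternative 3: C3–C6 is cut. The (bromomethyl)dimethylsilyl ether A6 of the C7 carbinol of a 2-aryl-2,5-dihydrofuran is treated with Bu3SnH. The silylmethyl radical adds 6-endo to C3 and the C4 radical takes up hydrogen, giving the cis-fused siloxane A7. Tamao oxidation and oxidation of the C7 carbinol would follow.
- Merit: the tether delivers C6 cis to the C7-bearing carbon, and the fully substituted C4 disfavours the 5-exo mode.
- Weak points:
  - A6 needs its own multi-step, enantioselective preparation.
  - The C7 carbinol stereocentre is made only to be destroyed.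
  - The C2–H of A6 is benzylic, allylic and α to oxygen, so it is exposed to hydrogen abstraction.
  - The end game needs selective oxidation of a secondary benzylic alcohol beside a primary one, plus stoichiometric tin.
- Comparison: its stereocontrol by ring constraint is at least as secure as substrate control, but the chosen plan gets the same C3/C4 relationship from the trans lactone in far fewer steps.

Key step: step 7

Assumption: the atom labels of 15 (O1, C2–C5, C6 = hydroxymethyl carbon, C7 = carbonyl carbon) are kept for the corresponding atoms of all intermediates; (−)-menthol is the only source of chirality.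

## Route

Step 1
Reactants: 1 furfural (furan-2-carbaldehyde)
Product: 3 5-hydroxyfuran-2(5H)-one (racemic), via furfural endoperoxide 2 (not isolated)
Conditions: O2, methylene blue (cat.), visible light, MeOH, rt
Reagents that add atoms: dioxygen, O=O
Why: Sensitised singlet-oxygen [4+2] cycloaddition across C2/C5 of the furan gives endoperoxide 2; methanol adds to the formyl group and the peroxide fragments with loss of methyl formate, leaving the hydroxybutenolide (classical furfural photooxygenation).

Step 2
Reactants: 3 5-hydroxyfuran-2(5H)-one; 4 (−)-menthol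
Product: 5 (5R)-5-[(1R,2S,5R)-2-isopropyl-5-methylcyclohexyloxy]furan-2(5H)-one
Conditions: CSA (cat.), toluene, reflux, Dean–Stark; crystallisation from petroleum ether, mother liquor re-equilibrated (CSA cat.) and recrystallised
Reagents that add atoms: none
Why: Acid-catalysed acetalisation of the pseudo-acid hydroxyl; the C5 epimers interconvert through the oxocarbenium ion and the (5R) epimer is the crystalline one, so crystallisation-induced diastereomer transformation should funnel the material to 5, with C5 set by the menthyl group.

Step 3
Reactants: 6 3,4-dimethoxybenzaldehyde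
Product: 7 2-(3,4-dimethoxyphenyl)-1,3-dithiane
Conditions: HS(CH2)3SH, BF3·OEt2, CH2Cl2, 0 °C → rt
Reagents that add atoms: propane-1,3-dithiol, SCCCS
Why: Lewis-acid-promoted dithioacetalisation of an aromatic aldehyde, giving the Corey–Seebach acyl-anion precursor.

Step 4
Reactants: 7 2-(3,4-dimethoxyphenyl)-1,3-dithiane; 5 (5R)-menthyloxybutenolide; 8 3,4,5-trimethoxybenzyl bromide
Product: 11 (3R,4R,5R)-4-[2-(3,4-dimethoxyphenyl)-1,3-dithian-2-yl]-5-[(1R,2S,5R)-menthyloxy]-3-(3,4,5-trimethoxybenzyl)dihydrofuran-2(3H)-one, via lithiated dithiane 9 (not isolated), via lithium lactone enolate 10 (not isolated)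
Conditions: n-BuLi, THF, −30 °C; then 5, −78 °C; then 8, TMEDA, −78 °C → rt
Reagents that add atoms: none
Why: The aryl-stabilised dithiane anion 9 undergoes Michael addition to C4 of 5 on the face anti to the C5 menthyloxy group (C4 set by C5); enolate 10 is then benzylated by 8 at C3 trans to the bulky C4 substituent (C3 set by C4), a tandem conjugate addition–enolate alkylation well known for γ-alkoxybutenolides.

Step 5
Reactants: 11 dithianyl lactone
Product: 12 (3R,4R,5R)-4-[2-(3,4-dimethoxyphenyl)-1,3-dioxolan-2-yl]-5-[(1R,2S,5R)-menthyloxy]-3-(3,4,5-trimethoxybenzyl)dihydrofuran-2(3H)-one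
Conditions: PhI(OCOCF3)2, HOCH2CH2OH, MeCN, 0 °C → rt; aq. NaHCO3 work-up
Reagents that add atoms: ethylene glycol, OCCO
Why: Oxidative dethioacetalisation with a hypervalent iodine reagent in the presence of a diol: S-activation, opening to the thionium ion, capture by glycol and expulsion of the sulfur chain as the cyclic disulfide close the dioxolane directly, so the free ketone never forms; 11 has no hydroxyl to compete with the glycol, and the lactone, acetal and stereocentres are not touched.

Step 6
Reactants: 12 dioxolanyl lactone
Product: 13 (2R,3R)-2-[2-(3,4-dimethoxyphenyl)-1,3-dioxolan-2-yl]-3-(3,4,5-trimethoxybenzyl)butane-1,4-diol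
Conditions: LiAlH4, THF, 0 °C → rt; Na2SO4·10H2O quench
Reagents that add atoms: none
Why: Hydride reduction of the lactone carbonyl opens the ring, the menthyl hemiacetal at C5 collapses to an aldehyde that is reduced faster than it can enolise, and C6 and C5 both end as CH2OH with release of menthol; the dioxolane is inert to hydride and the basic work-up (with chromatography on Et3N-deactivated silica) keeps it intact.

Step 7
Reactants: 13 dioxolanyl diol
Product: 14 {(2S,3R,4R)-4-[2-(3,4-dimethoxyphenyl)-1,3-dioxolan-2-yl]-2-(3,4,5-trimethoxyphenyl)oxolan-3-yl}methanol (magnone B ethylene ketal)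
Conditions: DDQ (1.2 equiv), 2,6-dichloropyridine, 4 Å MS, ClCH2CH2Cl, 0 °C → rt
Reagents that add atoms: none
Why: DDQ forms a charge-transfer complex with the trimethoxyphenyl ring of 13, and electron transfer followed by loss of hydrogen from C2 (net hydride abstraction) gives the C2 benzylic cation, stabilised by the para methoxy group, as an ion pair with DDQH−. The C5 hydroxyl adds to this cation in a 5-exo-trig closure (ring O1–C2–C3–C4–C5), whereas the C6 hydroxyl could reach C2 only through a four-membered transition state and stays free. The closest known reaction type is the DDQ-mediated benzylic C–H oxidation of electron-rich arylalkanols with intramolecular capture by the alcohol, the reaction that turns dibenzylbutanediol lignans into 2-aryltetrahydrofurans. The new stereocentre C2 is controlled by C3 and C4: the planar cation closes through an envelope with the aryl group on the face opposite the C3 hydroxymethyl group and the bulky C4 ketal carbon, giving the 2,3-trans (2S) ether, and reversible ionisation of the benzylic ether can only drain a cis isomer toward the same, more stable product. Site selectivity is secured because C2–H is the only benzylic hydrogen in the molecule, the dimethoxyphenyl ring being attached to the fully substituted C7. Chemoselectivity against Friedel–Crafts closure of the dimethoxyphenyl ring onto C2 (a tetralin) rests on the faster capture by oxygen in a non-acidic medium. 2,6-Dichloropyridine and molecular sieves buffer DDQH2 and exclude water, so the dioxolane is neither opened nor transketalised by the C6 hydroxyl and no benzylic alcohol forms. Further oxidation of 14 at its remaining C2–H is to be limited by near-stoichiometric oxidant and low temperature.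

Step 8
Reactants: 14 magnone B ethylene ketal
Product: 15 magnone B, (3,4-dimethoxyphenyl)[(3R,4R,5S)-4-(hydroxymethyl)-5-(3,4,5-trimethoxyphenyl)oxolan-3-yl]methanone, (2S,3R,4R) in the ring numbering used here
Conditions: 1 M aq. HCl, THF, 0 °C → rt
Reagents that add atoms: water, O
Why: Acid-catalysed ketal hydrolysis through the oxocarbenium ion stabilised by the dimethoxyphenyl ring; dilute acid at or below room temperature should be too mild to enolise C4 or ionise the C2 benzylic ether, and no base is used, so E1cB opening of the β-alkoxy ketone is avoided.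

## Compound list

1 | furfural (furan-2-carbaldehyde) | O=Cc1ccco1 | starting material
2 | furfural endoperoxide (2,3,7-trioxabicyclo[2.2.1]hept-5-ene-1-carbaldehyde) | O=CC12OOC(C=C1)O2 | intermediate
3 | 5-hydroxyfuran-2(5H)-one (racemic) | O=C1C=CC(O)O1 | intermediate
4 | (−)-menthol, (1R,2S,5R)-2-isopropyl-5-methylcyclohexanol | CC(C)[C@@H]1CC[C@@H](C)C[C@H]1O | starting material
5 | (5R)-5-[(1R,2S,5R)-2-isopropyl-5-methylcyclohexyloxy]furan-2(5H)-one | O=C1C=C[C@H](O[C@@H]2C[C@H](C)CC[C@H]2C(C)C)O1 | intermediate
6 | 3,4-dimethoxybenzaldehyde | COc1ccc(C=O)cc1OC | starting material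
7 | 2-(3,4-dimethoxyphenyl)-1,3-dithiane | COc1ccc(C2SCCCS2)cc1OC | intermediate
8 | 3,4,5-trimethoxybenzyl bromide | COc1cc(CBr)cc(OC)c1OC | starting material
9 | 2-lithio-2-(3,4-dimethoxyphenyl)-1,3-dithiane | [Li]C1(c2ccc(OC)c(OC)c2)SCCCS1 | intermediate
10 | lithium (4R,5R)-4-[2-(3,4-dimethoxyphenyl)-1,3-dithian-2-yl]-5-[(1R,2S,5R)-menthyloxy]-4,5-dihydrofuran-2-olate | [Li]OC1=C[C@@H](C2(c3ccc(OC)c(OC)c3)SCCCS2)[C@H](O[C@@H]4C[C@H](C)CC[C@H]4C(C)C)O1 | intermediate
11 | (3R,4R,5R)-4-[2-(3,4-dimethoxyphenyl)-1,3-dithian-2-yl]-5-[(1R,2S,5R)-menthyloxy]-3-(3,4,5-trimethoxybenzyl)dihydrofuran-2(3H)-one | O=C1O[C@@H](O[C@@H]2C[C@H](C)CC[C@H]2C(C)C)[C@H](C3(c4ccc(OC)c(OC)c4)SCCCS3)[C@H]1Cc5cc(OC)c(OC)c(OC)c5 | intermediate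
12 | (3R,4R,5R)-4-[2-(3,4-dimethoxyphenyl)-1,3-dioxolan-2-yl]-5-[(1R,2S,5R)-menthyloxy]-3-(3,4,5-trimethoxybenzyl)dihydrofuran-2(3H)-one | O=C1O[C@@H](O[C@@H]2C[C@H](C)CC[C@H]2C(C)C)[C@H](C3(c4ccc(OC)c(OC)c4)OCCO3)[C@H]1Cc5cc(OC)c(OC)c(OC)c5 | intermediate
13 | (2R,3R)-2-[2-(3,4-dimethoxyphenyl)-1,3-dioxolan-2-yl]-3-(3,4,5-trimethoxybenzyl)butane-1,4-diol | COc1cc(C[C@@H](CO)[C@H](CO)C2(c3ccc(OC)c(OC)c3)OCCO2)cc(OC)c1OC | intermediate
14 | {(2S,3R,4R)-4-[2-(3,4-dimethoxyphenyl)-1,3-dioxolan-2-yl]-2-(3,4,5-trimethoxyphenyl)oxolan-3-yl}methanol | O1CCOC1(c2ccc(OC)c(OC)c2)[C@H]3CO[C@H](c4cc(OC)c(OC)c(OC)c4)[C@H]3CO | intermediate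
15 | magnone B, (3,4-dimethoxyphenyl)[(3R,4R,5S)-4-(hydroxymethyl)-5-(3,4,5-trimethoxyphenyl)oxolan-3-yl]methanone | COc1ccc(C(=O)[C@H]2CO[C@H](c3cc(OC)c(OC)c(OC)c3)[C@H]2CO)cc1OC | target

## Step count and risks

Total step count: 8. Longest linear sequence: 7 steps (1 → 3 → 5 → 11 → 12 → 13 → 14 → 15); the branch from 6 joins at step 4.

**Step 7 (key step).** Three processes may interfere. Hydride abstraction may be slow, because the para methoxy group of the trimethoxyphenyl ring is twisted out of conjugation and the dimethoxyphenyl ring competes for the oxidant by unproductive complexation. The product is itself a benzylic ether of an electron-rich ring, so a second oxidation at C2 may open the ring again. Friedel–Crafts capture of the cation by the dimethoxyphenyl ring, or transketalisation by the C6 hydroxyl, may intervene if the medium turns acidic. The fallback introduces the C2 oxygen together with the carbon; it sets out from enolate 10 (made from 5 and 7 as in step 4) and returns to the route at 15. Enolate 10 is trapped with 3,4,5-trimethoxybenzaldehyde A2 in place of 8 to give the aldol adduct F1 as carbinol epimers. LiAlH4 in THF reduces F1 to the dithianyl triol F2. CSA in CH2Cl2 ionises the benzylic carbinol of F2, and the C5 hydroxyl closes the ring under thermodynamic control to the 2,3-trans dithianyl tetrahydrofuran F3. PhI(OCOCF3)2 in MeCN–H2O then hydrolyses the dithiane of F3 to 15.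

**Step 5.** The exchange may stop at a hydroxyethyl monothioketal at the hindered C7, or the iodine oxidant may attack an electron-rich ring. The fallback is a two-stage exchange through the free ketone, from 11 back to 12. Alkylative hydrolysis of 11 (MeI, CaCO3, MeCN–H2O, 45 °C) gives the keto lactone F4; its all-trans arrangement is the stable one, so enolisation at C4 is harmless. Ketalisation of F4 with Me3SiOCH2CH2OSiMe3 and catalytic TMSOTf in CH2Cl2 at −78 → −20 °C gives 12.

**Step 4.** C-Benzylation of the hindered enolate 10 may be incomplete, with proton transfer from the product, or 9 may add partly in the 1,2-sense. The fallback is a stepwise sequence, from 10 back to 11. Enolate 10 is protonated (aq. NH4Cl) and the conjugate adduct F5 is isolated. F5 is deprotonated with LiN(i-Pr)2 in THF at −78 °C and alkylated with 8 in the presence of DMPU; the benzyl group again enters trans to the C4 substituent, giving 11.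

**Step 8.** Slow hydrolysis of the aryl dioxolane would call for stronger acid or longer times, which opens the way to epimerisation at C4 by enolisation, ionisation of the C2 benzylic ether, or diversion into a mixed ketal with the C6 hydroxyl. The fallback uses the far more labile dimethyl ketal, from 11, returning at 15. PhI(OCOCF3)2 in MeOH converts 11 into the dimethyl ketal lactone F6. LiAlH4 reduces F6 to the diol F7, which is kept away from acid to avoid internal transketalisation. The DDQ cyclisation of step 7 applied to F7 gives the tetrahydrofuran dimethyl ketal F8. Oxalic acid on wet silica gel in CH2Cl2 at 0 °C hydrolyses F8 to 15.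

## Further compounds

F1 | step 7 | (3S,4R,5R)-4-[2-(3,4-dimethoxyphenyl)-1,3-dithian-2-yl]-3-[hydroxy(3,4,5-trimethoxyphenyl)methyl]-5-[(1R,2S,5R)-menthyloxy]dihydrofuran-2(3H)-one (carbinol epimers) | O=C1O[C@@H](O[C@@H]2C[C@H](C)CC[C@H]2C(C)C)[C@H](C3(c4ccc(OC)c(OC)c4)SCCCS3)[C@H]1C(O)c5cc(OC)c(OC)c(OC)c5
F2 | step 7 | (2R,3R)-3-[2-(3,4-dimethoxyphenyl)-1,3-dithian-2-yl]-2-(hydroxymethyl)-1-(3,4,5-trimethoxyphenyl)butane-1,4-diol (C1 epimers) | OC(c1cc(OC)c(OC)c(OC)c1)[C@@H](CO)[C@H](CO)C2(c3ccc(OC)c(OC)c3)SCCCS2
F3 | step 7 | {(2S,3R,4R)-4-[2-(3,4-dimethoxyphenyl)-1,3-dithian-2-yl]-2-(3,4,5-trimethoxyphenyl)oxolan-3-yl}methanol | S1CCCSC1(c2ccc(OC)c(OC)c2)[C@H]3CO[C@H](c4cc(OC)c(OC)c(OC)c4)[C@H]3CO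
F4 | step 5 | (3R,4R,5R)-4-(3,4-dimethoxybenzoyl)-5-[(1R,2S,5R)-menthyloxy]-3-(3,4,5-trimethoxybenzyl)dihydrofuran-2(3H)-one | O=C1O[C@@H](O[C@@H]2C[C@H](C)CC[C@H]2C(C)C)[C@H](C(=O)c3ccc(OC)c(OC)c3)[C@H]1Cc4cc(OC)c(OC)c(OC)c4
F5 | step 4 | (4R,5R)-4-[2-(3,4-dimethoxyphenyl)-1,3-dithian-2-yl]-5-[(1R,2S,5R)-menthyloxy]dihydrofuran-2(3H)-one | O=C1C[C@@H](C2(c3ccc(OC)c(OC)c3)SCCCS2)[C@H](O[C@@H]4C[C@H](C)CC[C@H]4C(C)C)O1
F6 | step 8 | (3R,4R,5R)-4-[(3,4-dimethoxyphenyl)dimethoxymethyl]-5-[(1R,2S,5R)-menthyloxy]-3-(3,4,5-trimethoxybenzyl)dihydrofuran-2(3H)-one | O=C1O[C@@H](O[C@@H]2C[C@H](C)CC[C@H]2C(C)C)[C@H](C(OC)(OC)c3ccc(OC)c(OC)c3)[C@H]1Cc4cc(OC)c(OC)c(OC)c4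
F7 | step 8 | (2R,3R)-2-[(3,4-dimethoxyphenyl)dimethoxymethyl]-3-(3,4,5-trimethoxybenzyl)butane-1,4-diol | COc1cc(C[C@@H](CO)[C@H](CO)C(OC)(OC)c2ccc(OC)c(OC)c2)cc(OC)c1OC
F8 | step 8 | {(2S,3R,4R)-4-[(3,4-dimethoxyphenyl)dimethoxymethyl]-2-(3,4,5-trimethoxyphenyl)oxolan-3-yl}methanol | COC(OC)(c1ccc(OC)c(OC)c1)[C@H]2CO[C@H](c3cc(OC)c(OC)c(OC)c3)[C@H]2CO
A1 | alternative 1 | trans-4-[2-(3,4-dimethoxyphenyl)-1,3-dithian-2-yl]-3-[hydroxy(3,4,5-trimethoxyphenyl)methyl]-5-[(1R,2S,5R)-menthyloxy]dihydrofuran-2(3H)-one (carbinol epimers) | O=C1O[C@@H](O[C@@H]2C[C@H](C)CC[C@H]2C(C)C)[C@H](C3(c4ccc(OC)c(OC)c4)SCCCS3)[C@H]1C(O)c5cc(OC)c(OC)c(OC)c5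
A2 | alternative 1 | 3,4,5-trimethoxybenzaldehyde | COc1cc(C=O)cc(OC)c1OC
A3 | alternative 2 | (S)-2-(3,4,5-trimethoxyphenyl)-2,5-dihydrofuran | COc1cc([C@@H]2C=CCO2)cc(OC)c1OC
A4 | alternative 2 | 4-ethynyl-1,2-dimethoxybenzene | C#Cc1ccc(OC)c(OC)c1
A5 | alternative 2 | cis-fused 6-(3,4-dimethoxyphenyl)-2-(3,4,5-trimethoxyphenyl)-3-oxabicyclo[3.2.0]hept-6-ene, C2 aryl group on the face opposite the cyclobutene | C1(c2ccc(OC)c(OC)c2)=C[C@@H]3[C@@H](c4cc(OC)c(OC)c(OC)c4)OC[C@H]13
A6 | alternative 3 | (bromomethyl)dimethylsilyl ether of (3,4-dimethoxyphenyl)[(5S)-5-(3,4,5-trimethoxyphenyl)-2,5-dihydrofuran-3-yl]methanol (carbinol configuration as in A7) | BrC[Si](C)(C)O[C@H](c1ccc(OC)c(OC)c1)C2=C[C@@H](c3cc(OC)c(OC)c(OC)c3)OC2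
A7 | alternative 3 | cis-fused bicyclic siloxane: six-membered ring C6H2–SiMe2–O–C7H(3,4-dimethoxyphenyl) fused across C3–C4 of the (2S)-2-(3,4,5-trimethoxyphenyl)tetrahydrofuran | C[Si]1(C)O[C@H](c2ccc(OC)c(OC)c2)[C@H]3CO[C@H](c4cc(OC)c(OC)c(OC)c4)[C@H]3C1
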